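**Plan**

- Retrosynthesis: after removal of two N-sulfonyl activating groups, both C=C bonds of the quinone ring are cut, C2(OMe)=C3(indolyl) and C5(prenyl)=C6(indolyl). This divides the ring into two indolyl–C(=O)–C(=O)–CH2X units (X = OMe and X = CH2CH=CMe2). Each diketone is cut at its C(=O)–CH2 bond back to one indol-3-ylglyoxylic Weinreb amide, made from indole and oxalyl chloride.
- Enabling feature: in the quinone ring each C=C joins an indolyl-bearing carbon (a latent aryl ketone carbon) to a carbon that is alpha to the far ring carbonyl and carries OMe or prenyl (a latent enolisable CH2). The ring is therefore two 1-(indol-3-yl)-1,2-diketones joined head to tail, already at quinone oxidation level. These are the same pairs of carbons that the head-to-tail union of two indolylpyruvate units joins in the biosynthesis of bis-indolylquinones, with the polarity inverted.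
- Forward: indole → Weinreb amide → two diketones (parallel Grignard additions) → N-tosylation of each (activation of the indolyl ketone carbon) → crossed double aldol condensation that builds the quinone ring, the only ring formed in the route, with OMe and prenyl already in place → removal of both tosyl groups.
- Stereochemistry: the target has no stereocentre and no configured double bond. The stereocentres of the bis-aldol intermediate vanish on dehydration.

Key step: step 6

**Route**

Step 1
Reactants: 1 1H-indole
Product: 3 2-(1H-indol-3-yl)-N-methoxy-N-methyl-2-oxoacetamide, via indol-3-ylglyoxylyl chloride 2 (not isolated)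
Conditions: (COCl)2, Et2O, 0 °C; then MeONHMe·HCl, Et3N, CH2Cl2, 0 °C → rt
Reagents that add atoms: oxalyl chloride ClC(=O)C(=O)Cl; N,O-dimethylhydroxylamine hydrochloride CNOC.Cl
Why: Uncatalysed C3 acylation of indole by oxalyl chloride (Speeter–Anthony acylation) followed by amide formation from the acid chloride should give the Weinreb amide.

Step 2
Reactants: 3 2-(1H-indol-3-yl)-N-methoxy-N-methyl-2-oxoacetamide; 4 5-bromo-2-methylpent-2-ene
Product: 6 1-(1H-indol-3-yl)-6-methylhept-5-ene-1,2-dione, via homoprenylmagnesium bromide 5 (not isolated)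
Conditions: 4, Mg, THF, rt; then 3 (2.5 equiv of 5 per 3), THF, −40 → 0 °C; aq. NH4Cl
Reagents that add atoms: none
Why: Weinreb ketone synthesis, in which the first equivalent of 5 deprotonates N–H and so turns the indolyl ketone into an unreactive vinylogous amidate, while the second equivalent adds only to the N-methoxy-N-methylamide carbonyl, whose magnesium chelate survives until work-up and prevents over-addition.

Step 3
Reactants: 3 2-(1H-indol-3-yl)-N-methoxy-N-methyl-2-oxoacetamide; 7 chloro(methoxy)methane
Product: 9 1-(1H-indol-3-yl)-3-methoxypropane-1,2-dione, via methoxymethylmagnesium chloride 8 (not isolated)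
Conditions: 7, Mg, HgCl2 (cat.), THF/CH2(OMe)2, −25 °C; then 3 (2.5 equiv of 8 per 3), −25 → 0 °C; aq. NH4Cl
Reagents that add atoms: none
Why: Weinreb ketone synthesis with the same chemoselectivity as in step 2 (N-magnesiated indolyl ketone inert, chelated tetrahedral adduct stable), the alkoxymethyl Grignard reagent being made and used below 0 °C because it decomposes on warming.

Step 4
Reactants: 6 1-(1H-indol-3-yl)-6-methylhept-5-ene-1,2-dione
Product: 10 6-methyl-1-[1-(4-methylbenzenesulfonyl)-1H-indol-3-yl]hept-5-ene-1,2-dione
Conditions: TsCl, Et3N, DMAP (cat.), CH2Cl2, 0 °C → rt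
Reagents that add atoms: 4-methylbenzenesulfonyl chloride Cc1ccc(cc1)S(Cl)(=O)=O
Why: DMAP-catalysed N-sulfonylation of the acidic N–H of a 3-acylindole should install the electron-withdrawing group that stops nitrogen lone-pair donation into the indolyl ketone and removes the acidic N–H before the key step.

Step 5
Reactants: 9 1-(1H-indol-3-yl)-3-methoxypropane-1,2-dione
Product: 11 3-methoxy-1-[1-(4-methylbenzenesulfonyl)-1H-indol-3-yl]propane-1,2-dione
Conditions: TsCl, Et3N, DMAP (cat.), CH2Cl2, 0 °C → rt
Reagents that add atoms: 4-methylbenzenesulfonyl chloride Cc1ccc(cc1)S(Cl)(=O)=O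
Why: The same N-sulfonylation of a 3-acylindole as in step 4, the N–H being far more acidic than the methylene next to the diketone so that nitrogen should react first.

Step 6
Reactants: 10 6-methyl-1-[1-(4-methylbenzenesulfonyl)-1H-indol-3-yl]hept-5-ene-1,2-dione; 11 3-methoxy-1-[1-(4-methylbenzenesulfonyl)-1H-indol-3-yl]propane-1,2-dione
Product: 13 2-methoxy-5-(3-methylbut-2-en-1-yl)-3,6-bis[1-(4-methylbenzenesulfonyl)-1H-indol-3-yl]cyclohexa-2,5-diene-1,4-dione, via crossed bis-aldol 12 (not isolated)
Conditions: 10 (1 equiv), 11 (3 equiv), DBU (0.3 equiv, added last), 4 Å MS, MeCN, 0 → 40 °C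
Reagents that add atoms: none
Why: Proposed new method: DBU reversibly forms the enolates at the only enolisable carbons (the CH2OMe carbon of 11 and the C3 methylene of 10); one enolate adds to the indolyl ketone carbon of the other diketone, the second enolate then closes the ring onto the remaining indolyl ketone carbon to give 12, and two E1cB dehydrations give the quinone without any oxidant, because two 1,2-diketones less two molecules of water are already at quinone level. The closest known reaction type is the von Pechmann quinone synthesis, the base-mediated self-condensation of 1,2-diketones (butane-2,3-dione to 2,5-dimethylbenzoquinone, pentane-2,3-dione to duroquinone, 1-phenylpropane-1,2-dione to 2,5-diphenylbenzoquinone), extended here to the crossed pairing of two different heteroaryl diketones. The six-membered carbocycle closes by an intramolecular aldol addition in the 6-(enolendo)-exo-trig mode. No stereocentre remains in 13, the four stereocentres of 12 being destroyed by the dehydrations. The head-to-tail regiochemistry should be secured because each diketone has a single enolisable carbon and only attack on the partner's indolyl ketone carbon gives an adduct that can close a six-membered ring (adducts at the inner carbonyl can only revert by retro-aldol), while the N-sulfonyl groups keep those ketone carbons electrophilic. Crossed against homo pairing is not intrinsic and is secured by the threefold excess of 11, so that 10 should be consumed mainly in the crossed mode, the symmetrical dimethoxyquinone from 11 being removed by chromatography.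

Step 7
Reactants: 13 2-methoxy-5-(3-methylbut-2-en-1-yl)-3,6-bis[1-(4-methylbenzenesulfonyl)-1H-indol-3-yl]cyclohexa-2,5-diene-1,4-dione
Product: 14 2-methoxy-3,6-di(1H-indol-3-yl)-5-(3-methylbut-2-en-1-yl)cyclohexa-2,5-diene-1,4-dione
Conditions: Cs2CO3, anhydrous MeOH/THF, rt; aq. NH4Cl
Reagents that add atoms: none
Why: Nucleophilic N-desulfonylation of N-sulfonylindoles by methoxide (attack at sulfur) should be fast here because each departing indolide is conjugated to the quinone, and methoxide attack at the methoxy-bearing quinone carbon only exchanges OMe for OMe.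

**Compound list**

1 | 1H-indole | c1ccc2[nH]ccc2c1 | starting material
2 | 2-(1H-indol-3-yl)-2-oxoacetyl chloride | O=C(Cl)C(=O)c1c[nH]c2ccccc12 | intermediate
3 | 2-(1H-indol-3-yl)-N-methoxy-N-methyl-2-oxoacetamide | CON(C)C(=O)C(=O)c1c[nH]c2ccccc12 | intermediate
4 | 5-bromo-2-methylpent-2-ene | CC(C)=CCCBr | starting material
5 | (4-methylpent-3-en-1-yl)magnesium bromide | CC(C)=CCC[Mg]Br | intermediate
6 | 1-(1H-indol-3-yl)-6-methylhept-5-ene-1,2-dione | CC(C)=CCCC(=O)C(=O)c1c[nH]c2ccccc12 | intermediate
7 | chloro(methoxy)methane | COCCl | starting material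
8 | (methoxymethyl)magnesium chloride | COC[Mg]Cl | intermediate
9 | 1-(1H-indol-3-yl)-3-methoxypropane-1,2-dione | COCC(=O)C(=O)c1c[nH]c2ccccc12 | intermediate
10 | 6-methyl-1-[1-(4-methylbenzenesulfonyl)-1H-indol-3-yl]hept-5-ene-1,2-dione | CC(C)=CCCC(=O)C(=O)c1cn(S(=O)(=O)c2ccc(C)cc2)c2ccccc12 | intermediate
11 | 3-methoxy-1-[1-(4-methylbenzenesulfonyl)-1H-indol-3-yl]propane-1,2-dione | COCC(=O)C(=O)c1cn(S(=O)(=O)c2ccc(C)cc2)c2ccccc12 | intermediate
12 | 2,5-dihydroxy-3-methoxy-6-(3-methylbut-2-en-1-yl)-2,5-bis[1-(4-methylbenzenesulfonyl)-1H-indol-3-yl]cyclohexane-1,4-dione (mixture of diastereomers) | COC1C(O)(c2cn(S(=O)(=O)c3ccc(C)cc3)c3ccccc23)C(=O)C(CC=C(C)C)C(O)(c2cn(S(=O)(=O)c3ccc(C)cc3)c3ccccc23)C1=O | intermediate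
13 | 2-methoxy-5-(3-methylbut-2-en-1-yl)-3,6-bis[1-(4-methylbenzenesulfonyl)-1H-indol-3-yl]cyclohexa-2,5-diene-1,4-dione | COC1=C(c2cn(S(=O)(=O)c3ccc(C)cc3)c3ccccc23)C(=O)C(CC=C(C)C)=C(c2cn(S(=O)(=O)c3ccc(C)cc3)c3ccccc23)C1=O | intermediate
14 | 2-methoxy-3,6-di(1H-indol-3-yl)-5-(3-methylbut-2-en-1-yl)cyclohexa-2,5-diene-1,4-dione | COC1=C(c2c[nH]c3ccccc23)C(=O)C(CC=C(C)C)=C(c2c[nH]c3ccccc23)C1=O | target

**Step count**

Total steps: 7. Longest linear sequence: 5 (steps 1, 2, 4, 6, 7 or steps 1, 3, 5, 6, 7).

**Steps most likely to fail**

Step 6. The following processes may compete: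
- homo pairing of either diketone;
- aldol addition at the inner carbonyl followed by irreversible dehydration;
- stalling at the bis-aldol stage;
- loss of an N-sulfonyl group through hydroxide formed from the released water, which would deactivate the indolyl ketone;
- base-induced isomerisation of the prenylquinone.

The fallback uses known chemistry only, sets out from 1 and comes back to the route at 14. Acid-promoted double conjugate addition of 1 to 2,5-dibromo-1,4-benzoquinone with re-oxidation (AcOH, then DDQ) should give 2,5-dibromo-3,6-di(1H-indol-3-yl)cyclohexa-2,5-diene-1,4-dione F1. Addition–elimination with one equivalent of NaOMe in MeOH/THF at 0 °C should exchange one bromide and give 2-bromo-5-methoxy-3,6-di(1H-indol-3-yl)cyclohexa-2,5-diene-1,4-dione F2, the first methoxy group slowing the second exchange. Stille coupling of F2 with tributyl(3-methylbut-2-en-1-yl)stannane (Pd(PPh3)4, CuI, dioxane, 80 °C) should then give 14 directly.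

Step 3. The alkoxymethyl Grignard reagent may decompose before it adds, or proton transfer may outrun addition, so that 3 is recovered. The fallback sets out from 1 and comes back at 11, step 5 then not being needed. Iodination (I2, KOH, DMF) should give 3-iodo-1H-indole F3. N-Sulfonylation (NaH, TsCl, THF) should give 3-iodo-1-(4-methylbenzenesulfonyl)-1H-indole F4. Sonogashira coupling with 3-methoxyprop-1-yne (PdCl2(PPh3)2, CuI, Et3N) should give 3-(3-methoxyprop-1-yn-1-yl)-1-(4-methylbenzenesulfonyl)-1H-indole F5. Oxidation of the alkyne to the 1,2-diketone (PdCl2 cat., DMSO, 120 °C) should then give 11.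

Step 7. Methoxide or adventitious hydroxide may attack the quinone (loss of the methyl ether), the methyl sulfonate formed may N-methylate an indolide, or the base may isomerise the prenylquinone. The fallback sets out from 13 and comes back at 14 and replaces nucleophilic by reductive cleavage. Mg in MeOH with sonication should first reduce the quinone to its hydroquinone, which is inert to base and nucleophiles, and then cleave both N–S bonds by electron transfer to give 2-methoxy-3,6-di(1H-indol-3-yl)-5-(3-methylbut-2-en-1-yl)benzene-1,4-diol F6. Oxidation of F6 with air or Ag2O should return the quinone 14.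

**Further compounds**

F1 | step 6 | 2,5-dibromo-3,6-di(1H-indol-3-yl)cyclohexa-2,5-diene-1,4-dione | BrC1=C(c2c[nH]c3ccccc23)C(=O)C(Br)=C(c2c[nH]c3ccccc23)C1=O
F2 | step 6 | 2-bromo-5-methoxy-3,6-di(1H-indol-3-yl)cyclohexa-2,5-diene-1,4-dione | COC1=C(c2c[nH]c3ccccc23)C(=O)C(Br)=C(c2c[nH]c3ccccc23)C1=O
F3 | step 3 | 3-iodo-1H-indole | Ic1c[nH]c2ccccc12
F4 | step 3 | 3-iodo-1-(4-methylbenzenesulfonyl)-1H-indole | Cc1ccc(cc1)S(=O)(=O)n1cc(I)c2ccccc12
F5 | step 3 | 3-(3-methoxyprop-1-yn-1-yl)-1-(4-methylbenzenesulfonyl)-1H-indole | COCC#Cc1cn(S(=O)(=O)c2ccc(C)cc2)c2ccccc12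
F6 | step 7 | 2-methoxy-3,6-di(1H-indol-3-yl)-5-(3-methylbut-2-en-1-yl)benzene-1,4-diol | COc1c(O)c(-c2c[nH]c3ccccc23)c(CC=C(C)C)c(O)c1-c1c[nH]c2ccccc12
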